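**Retrosynthetic overview**

- Feature: in the cis-fused hexahydrocyclopenta[c]isoxazole (N1, O2, C3, C3a, C4–C6, C6a) H3, H3a and H6a are all cis. The C3 chain therefore points into the concave face, syn to C4, which is the less stable arrangement, and C3 has to be set by a catalyst as the O2–C3 bond forms.
- C3 side chain: cut at the C1'=C2' alkene, giving a C3 vinyl group that is joined to 3-(oct-7-enyl)pyridine by cross-metathesis and then reduced with diimide.
- O2–C3: iridium–phosphoramidite allylic etherification in which the N–OH oxygen closes onto an (E)-allylic methyl carbonate carried by C3a. This closes the isoxazolidine, the only ring made; the cyclopentane with C3a/C6a is bought as (1S,2R)-cis-2-aminocyclopentanecarboxylic acid.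
- Precursor: Boc-amino acid → alcohol → one-pot oxidation/Wittig → DIBAL → methyl carbonate; then Boc removal, reductive amination with 12-(pyridin-3-yl)dodecanal, N-oxidation with benzoyl peroxide and hydrazinolysis, so that the free N–OH appears only just before cyclisation.
- Pyridine chains: the C8 alkenyl chain comes from lateral lithiation of 3-methylpyridine, the C12 chain from Sonogashira coupling of 3-bromopyridine with dodec-11-yn-1-ol and hydrogenation.

Key step: step 14

Assumption: cross-metathesis should give an E/Z mixture at the new alkene; it is carried on unseparated because step 16 removes the double bond (E isomer drawn).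
Assumption: the ligand enantiomer in step 14 follows the empirical face rule of the BINOL/bis(1-phenylethyl)amine phosphoramidite family. The C3 configuration of 22 would be checked by NOE (H3/H3a), and the antipodal ligand would be used if the rule does not transfer to this substrate.

**Route**

Step 1
Reactants: 1 3-methylpyridine; 2 7-bromohept-1-ene
Product: 4 3-(oct-7-en-1-yl)pyridine, via (pyridin-3-ylmethyl)lithium 3 (not isolated)
Conditions: LDA (1.1 equiv), THF, −78 °C, 1 h; then 2, −78 °C → rt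
Reagents that add atoms: none
Why: Lateral lithiation of 3-methylpyridine gives the picolyl anion, which should alkylate the primary bromide by SN2 without touching the terminal alkene.

Step 2
Reactants: 5 3-bromopyridine; 6 dodec-11-yn-1-ol
Product: 7 12-(pyridin-3-yl)dodec-11-yn-1-ol
Conditions: Pd(PPh3)2Cl2 (2 mol %), CuI (4 mol %), Et3N, 60 °C, Ar
Reagents that add atoms: none
Why: In this Sonogashira coupling Pd(0) inserts into the C–Br bond of the electron-poor bromopyridine and the copper acetylide transmetalates, so the aryl alkyne should form without protection of the remote primary alcohol.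

Step 3
Reactants: 7 12-(pyridin-3-yl)dodec-11-yn-1-ol
Product: 8 12-(pyridin-3-yl)dodecan-1-ol
Conditions: H2 (1 atm), 10% Pd/C, EtOH, rt
Reagents that add atoms: none
Why: Heterogeneous catalytic hydrogenation saturates the alkyne fully, while the pyridine ring is not reduced over Pd/C at 1 atm in a neutral solvent.

Step 4
Reactants: 8 12-(pyridin-3-yl)dodecan-1-ol
Product: 9 12-(pyridin-3-yl)dodecanal
Conditions: IBX (1.5 equiv), EtOAc, 80 °C
Reagents that add atoms: none
Why: IBX oxidation of a primary alcohol stops at the aldehyde and tolerates the basic pyridine.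

Step 5
Reactants: 10 (1S,2R)-2-aminocyclopentane-1-carboxylic acid
Product: 11 (1S,2R)-2-[(tert-butoxycarbonyl)amino]cyclopentane-1-carboxylic acid
Conditions: Boc2O, NaOH, dioxane/H2O, 0 °C → rt; then aq. HCl to pH 3
Reagents that add atoms: di-tert-butyl dicarbonate, CC(C)(C)OC(=O)OC(=O)OC(C)(C)C
Why: Schotten–Baumann carbamate formation protects nitrogen without affecting either stereocentre.

Step 6
Reactants: 11 (1S,2R)-2-[(tert-butoxycarbonyl)amino]cyclopentane-1-carboxylic acid
Product: 12 tert-butyl N-[(1R,2S)-2-(hydroxymethyl)cyclopentyl]carbamate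
Conditions: BH3·THF, THF, 0 °C → rt; MeOH quench
Reagents that add atoms: none
Why: Borane reduces the carboxylic acid chemoselectively in the presence of the carbamate and without an enolisable intermediate, so the cis relationship should be kept.

Step 7
Reactants: 12 tert-butyl N-[(1R,2S)-2-(hydroxymethyl)cyclopentyl]carbamate
Product: 14 methyl (2E)-3-[(1R,2R)-2-[(tert-butoxycarbonyl)amino]cyclopentyl]prop-2-enoate, via Boc-amino aldehyde 13 (not isolated)
Conditions: IBX (1.5 equiv), Ph3P=CHCO2Me (1.5 equiv), DMSO, rt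
Reagents that add atoms: methyl (triphenyl-λ5-phosphanylidene)acetate, COC(=O)C=P(c1ccccc1)(c1ccccc1)c1ccccc1
Why: In this one-pot IBX oxidation/Wittig olefination the neutral stabilised ylide traps the epimerisable cis aldehyde as it forms and should give the E enoate.

Step 8
Reactants: 14 methyl (2E)-3-[(1R,2R)-2-[(tert-butoxycarbonyl)amino]cyclopentyl]prop-2-enoate
Product: 15 tert-butyl N-[(1R,2R)-2-[(1E)-3-hydroxyprop-1-en-1-yl]cyclopentyl]carbamate
Conditions: DIBAL-H (3.5 equiv), CH2Cl2, −78 °C; aq. Rochelle salt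
Reagents that add atoms: none
Why: DIBAL-H reduces the enoate 1,2 to the allylic alcohol at low temperature while the Boc carbamate survives.

Step 9
Reactants: 15 tert-butyl N-[(1R,2R)-2-[(1E)-3-hydroxyprop-1-en-1-yl]cyclopentyl]carbamate
Product: 16 tert-butyl N-[(1R,2R)-2-[(1E)-3-[(methoxycarbonyl)oxy]prop-1-en-1-yl]cyclopentyl]carbamate
Conditions: ClCO2Me, pyridine, CH2Cl2, 0 °C
Reagents that add atoms: methyl chloroformate, COC(=O)Cl
Why: O-acylation of the primary allylic alcohol installs the carbonate leaving group; the carbamate N–H is too weakly nucleophilic to compete.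

Step 10
Reactants: 16 tert-butyl N-[(1R,2R)-2-[(1E)-3-[(methoxycarbonyl)oxy]prop-1-en-1-yl]cyclopentyl]carbamate
Product: 17 (2E)-3-[(1R,2R)-2-aminocyclopentyl]prop-2-en-1-yl methyl carbonate
Conditions: TFA/CH2Cl2 (1:4), 0 °C; aq. NaHCO3; free base used at once
Reagents that add atoms: none
Why: Acidolysis of the Boc group (loss of isobutene and CO2) should be faster than ionisation of the primary allylic carbonate at 0 °C.

Step 11
Reactants: 17 (2E)-3-[(1R,2R)-2-aminocyclopentyl]prop-2-en-1-yl methyl carbonate; 9 12-(pyridin-3-yl)dodecanal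
Product: 19 methyl (2E)-3-[(1R,2R)-2-{[12-(pyridin-3-yl)dodecyl]amino}cyclopentyl]prop-2-en-1-yl carbonate, via aldimine 18 (not isolated)
Conditions: NaBH(OAc)3 (1.5 equiv), AcOH (cat.), DCE, rt
Reagents that add atoms: none
Why: Reductive amination with triacetoxyborohydride should stop at mono-alkylation of the α-branched primary amine and does not reduce the carbonate or the alkene.

Step 12
Reactants: 19 methyl (2E)-3-[(1R,2R)-2-{[12-(pyridin-3-yl)dodecyl]amino}cyclopentyl]prop-2-en-1-yl carbonate
Product: 20 methyl (2E)-3-[(1R,2R)-2-{(benzoyloxy)[12-(pyridin-3-yl)dodecyl]amino}cyclopentyl]prop-2-en-1-yl carbonate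
Conditions: (BzO)2 (1.1 equiv), K2HPO4 (1.5 equiv), DMF, rt
Reagents that add atoms: dibenzoyl peroxide, O=C(OOC(=O)c1ccccc1)c1ccccc1
Why: The secondary amine attacks the peroxide oxygen (electrophilic N-oxidation with a diacyl peroxide) and the N–O bond is delivered already O-protected; the much less nucleophilic pyridine and the alkene should not react.

Step 13
Reactants: 20 methyl (2E)-3-[(1R,2R)-2-{(benzoyloxy)[12-(pyridin-3-yl)dodecyl]amino}cyclopentyl]prop-2-en-1-yl carbonate
Product: 21 methyl (2E)-3-[(1R,2R)-2-{hydroxy[12-(pyridin-3-yl)dodecyl]amino}cyclopentyl]prop-2-en-1-yl carbonate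
Conditions: N2H4·H2O (2 equiv), THF, 0 °C, Ar; used directly
Reagents that add atoms: none
Why: The O-acyl hydroxylamine is an activated ester, so hydrazinolysis should be far faster than attack on the alkyl carbonate.

Step 14
Reactants: 21 methyl (2E)-3-[(1R,2R)-2-{hydroxy[12-(pyridin-3-yl)dodecyl]amino}cyclopentyl]prop-2-en-1-yl carbonate
Product: 22 (3S,3aS,6aR)-3-ethenyl-1-[12-(pyridin-3-yl)dodecyl]hexahydro-1H-cyclopenta[c][1,2]oxazole
Conditions: [Ir(cod)Cl]2 (2.5 mol %), (Sa,Sc,Sc)-O,O'-(1,1'-binaphthyl-2,2'-diyl) N,N-bis(1-phenylethyl)phosphoramidite (5 mol %), TBD (8 mol %), THF (0.03 M), rt → 35 °C, Ar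
Reagents that add atoms: none
Why: The TBD-activated cyclometalated Ir(I)–phosphoramidite complex binds one enantioface of the (E)-alkene and ionises the carbonate with inversion to a (π-allyl)Ir(III) species, releasing CO2 and methoxide, which deprotonates N–OH; the hydroxylamine oxygen then attacks the substituted allyl terminus anti to iridium, so the face chosen by the ligand becomes the configuration at C3. This is the known iridium-catalysed branched-selective asymmetric allylic etherification with hydroxylamine-type oxygen nucleophiles, run intramolecularly as in known Ir-allyl cyclisations to vinyl-substituted five-membered heterocycles. The isoxazolidine (N1–O2–C3–C3a–C6a) closes by 5-exo attack forming O2–C3; 7-endo attack at the CH2 terminus is disfavoured by the branched preference of iridium and by ring size, and N attack would need a four-membered ring. C3 is the only new stereocentre and is set by the ligand: the (Sa,Sc,Sc) enantiomer is the one expected to place oxygen so that H3 ends up cis to H3a (3S), against the substrate's own leaning towards the epimer with vinyl on the convex face. The cis C3a/C6a pair inherited from 10 fixes the ring fusion and is not at risk under these near-neutral conditions. High dilution should suppress intermolecular O-allylation.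

Step 15
Reactants: 22 (3S,3aS,6aR)-3-ethenyl-1-[12-(pyridin-3-yl)dodecyl]hexahydro-1H-cyclopenta[c][1,2]oxazole; 4 3-(oct-7-en-1-yl)pyridine (3 equiv)
Product: 23 (3S,3aS,6aR)-1-[12-(pyridin-3-yl)dodecyl]-3-[(1E)-8-(pyridin-3-yl)oct-1-en-1-yl]hexahydro-1H-cyclopenta[c][1,2]oxazole (E/Z mixture)
Conditions: TsOH·H2O (1.05 equiv per pyridine N), Hoveyda–Grubbs II (10 mol %), CH2Cl2, 40 °C; aq. NaHCO3
Reagents that add atoms: none
Why: In this olefin cross-metathesis the pyridines are masked as pyridinium tosylates, and the excess unhindered terminal alkene should couple with the α-branched vinyl group with loss of ethene; C3 is not involved.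

Step 16
Reactants: 23 (3S,3aS,6aR)-1-[12-(pyridin-3-yl)dodecyl]-3-[(1E)-8-(pyridin-3-yl)oct-1-en-1-yl]hexahydro-1H-cyclopenta[c][1,2]oxazole
Product: 24 (3S,3aS,6aR)-1-[12-(pyridin-3-yl)dodecyl]-3-[8-(pyridin-3-yl)octyl]hexahydro-1H-cyclopenta[c][1,2]oxazole
Conditions: TsNHNH2 (excess, portionwise), NaOAc, DME/H2O, 85 °C
Reagents that add atoms: none
Why: Diimide reduction transfers H2 concertedly to the C=C bond of either alkene isomer and should leave the N–O bond, the pyridines and all three stereocentres untouched.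

**Compound list**

1 | 3-methylpyridine | Cc1cccnc1 | starting material
2 | 7-bromohept-1-ene | C=CCCCCCBr | starting material
3 | (pyridin-3-ylmethyl)lithium | [Li]Cc1cccnc1 | intermediate (not isolated)
4 | 3-(oct-7-en-1-yl)pyridine | C=CCCCCCCc1cccnc1 | intermediate
5 | 3-bromopyridine | Brc1cccnc1 | starting material
6 | dodec-11-yn-1-ol | OCCCCCCCCCCC#C | starting material
7 | 12-(pyridin-3-yl)dodec-11-yn-1-ol | OCCCCCCCCCCC#Cc1cccnc1 | intermediate
8 | 12-(pyridin-3-yl)dodecan-1-ol | OCCCCCCCCCCCCc1cccnc1 | intermediate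
9 | 12-(pyridin-3-yl)dodecanal | O=CCCCCCCCCCCCc1cccnc1 | intermediate
10 | (1S,2R)-2-aminocyclopentane-1-carboxylic acid | OC(=O)[C@H]1CCC[C@H]1N | starting material
11 | (1S,2R)-2-[(tert-butoxycarbonyl)amino]cyclopentane-1-carboxylic acid | OC(=O)[C@H]1CCC[C@H]1NC(=O)OC(C)(C)C | intermediate
12 | tert-butyl N-[(1R,2S)-2-(hydroxymethyl)cyclopentyl]carbamate | OC[C@H]1CCC[C@H]1NC(=O)OC(C)(C)C | intermediate
13 | tert-butyl N-[(1R,2S)-2-formylcyclopentyl]carbamate | O=C[C@H]1CCC[C@H]1NC(=O)OC(C)(C)C | intermediate (not isolated)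
14 | methyl (2E)-3-[(1R,2R)-2-[(tert-butoxycarbonyl)amino]cyclopentyl]prop-2-enoate | COC(=O)/C=C/[C@H]1CCC[C@H]1NC(=O)OC(C)(C)C | intermediate
15 | tert-butyl N-[(1R,2R)-2-[(1E)-3-hydroxyprop-1-en-1-yl]cyclopentyl]carbamate | OC/C=C/[C@H]1CCC[C@H]1NC(=O)OC(C)(C)C | intermediate
16 | tert-butyl N-[(1R,2R)-2-[(1E)-3-[(methoxycarbonyl)oxy]prop-1-en-1-yl]cyclopentyl]carbamate | COC(=O)OC/C=C/[C@H]1CCC[C@H]1NC(=O)OC(C)(C)C | intermediate
17 | (2E)-3-[(1R,2R)-2-aminocyclopentyl]prop-2-en-1-yl methyl carbonate | COC(=O)OC/C=C/[C@H]1CCC[C@H]1N | intermediate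
18 | (2E)-3-[(1R,2R)-2-{[12-(pyridin-3-yl)dodecylidene]amino}cyclopentyl]prop-2-en-1-yl methyl carbonate | COC(=O)OC/C=C/[C@H]1CCC[C@H]1N=CCCCCCCCCCCCc1cccnc1 | intermediate (not isolated)
19 | methyl (2E)-3-[(1R,2R)-2-{[12-(pyridin-3-yl)dodecyl]amino}cyclopentyl]prop-2-en-1-yl carbonate | COC(=O)OC/C=C/[C@H]1CCC[C@H]1NCCCCCCCCCCCCc1cccnc1 | intermediate
20 | methyl (2E)-3-[(1R,2R)-2-{(benzoyloxy)[12-(pyridin-3-yl)dodecyl]amino}cyclopentyl]prop-2-en-1-yl carbonate | COC(=O)OC/C=C/[C@H]1CCC[C@H]1N(OC(=O)c1ccccc1)CCCCCCCCCCCCc1cccnc1 | intermediate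
21 | methyl (2E)-3-[(1R,2R)-2-{hydroxy[12-(pyridin-3-yl)dodecyl]amino}cyclopentyl]prop-2-en-1-yl carbonate | COC(=O)OC/C=C/[C@H]1CCC[C@H]1N(O)CCCCCCCCCCCCc1cccnc1 | intermediate (key-step precursor)
22 | (3S,3aS,6aR)-3-ethenyl-1-[12-(pyridin-3-yl)dodecyl]hexahydro-1H-cyclopenta[c][1,2]oxazole | c1cncc(CCCCCCCCCCCCN2O[C@@H](C=C)[C@H]3CCC[C@H]32)c1 | intermediate (key-step product)
23 | (3S,3aS,6aR)-1-[12-(pyridin-3-yl)dodecyl]-3-[(1E)-8-(pyridin-3-yl)oct-1-en-1-yl]hexahydro-1H-cyclopenta[c][1,2]oxazole | c1cncc(CCCCCCCCCCCCN2O[C@@H](/C=C/CCCCCCc4cccnc4)[C@H]3CCC[C@H]32)c1 | intermediate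
24 | (3S,3aS,6aR)-1-[12-(pyridin-3-yl)dodecyl]-3-[8-(pyridin-3-yl)octyl]hexahydro-1H-cyclopenta[c][1,2]oxazole | c1cncc(CCCCCCCCCCCCN2O[C@@H](CCCCCCCCc3cccnc3)[C@H]3CCC[C@H]32)c1 | target

**Step count**

Total: 16 steps. Longest linear sequence: 12 steps (steps 5–16, from amino acid 10).

**Steps most likely to fail**

1. Step 14. The ligand-selected ionisation may be mismatched with the adjacent C3a centre, so that oxidative addition is slow or facial selectivity erodes towards the 3R epimer. The pyridine nitrogen may also inhibit the catalyst, and the free hydroxylamine may be oxidised to a nitrone.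

   The fallback sets C3 by substrate-controlled hydride delivery to a cyclic N,O-oxocarbenium ion; it sets out from 10 and 9 and comes back at 22. Amino acid 10 would be esterified (SOCl2, MeOH) to methyl (1S,2R)-2-aminocyclopentane-1-carboxylate hydrochloride F1. Reductive alkylation with aldehyde 9 (NaBH(OAc)3, Et3N, DCE) would give methyl (1S,2R)-2-{[12-(pyridin-3-yl)dodecyl]amino}cyclopentane-1-carboxylate F2. N-oxidation with dibenzoyl peroxide/K2HPO4 would give methyl (1S,2R)-2-{(benzoyloxy)[12-(pyridin-3-yl)dodecyl]amino}cyclopentane-1-carboxylate F3, and hydrazinolysis would free methyl (1S,2R)-2-{hydroxy[12-(pyridin-3-yl)dodecyl]amino}cyclopentane-1-carboxylate F4. Warming in toluene should lactonise the N–OH onto the cis ester to give the cis-fused isoxazolidinone (3aS,6aR)-1-[12-(pyridin-3-yl)dodecyl]hexahydro-3H-cyclopenta[c][1,2]oxazol-3-one F5. Lithium (trimethylsilyl)acetylide at −78 °C should add once to give the hemiketal (3aS,6aR)-1-[12-(pyridin-3-yl)dodecyl]-3-[(trimethylsilyl)ethynyl]hexahydro-1H-cyclopenta[c][1,2]oxazol-3-ol F6. Et3SiH/BF3·OEt2 reduction of the derived oxocarbenium ion should deliver hydride from the convex face, leaving the alkynyl group on the concave face, in (3R,3aS,6aR)-1-[12-(pyridin-3-yl)dodecyl]-3-[(trimethylsilyl)ethynyl]hexahydro-1H-cyclopenta[c][1,2]oxazole F7; the descriptor is 3R only because the alkynyl carbon outranks C3a. K2CO3/MeOH would give (3R,3aS,6aR)-3-ethynyl-1-[12-(pyridin-3-yl)dodecyl]hexahydro-1H-cyclopenta[c][1,2]oxazole F8, and Lindlar semi-hydrogenation (quinoline) would give 22.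

2. Step 15. Incompletely protonated basic nitrogens may deactivate the ruthenium carbene, and turnover at the hindered concave vinyl group may be slow, so that only the homodimer of 4 forms.

   The fallback replaces metathesis by hydroboration and B-alkyl Suzuki–Miyaura coupling; it sets out from 22 and from 3-methylpyridine 1 and comes back at 24. 3-Methylpyridine 1 would be lithiated as in step 1 and the anion 3 alkylated with 2-(3-bromopropyl)-1,3-dioxolane to 3-[4-(1,3-dioxolan-2-yl)butyl]pyridine F9. Aqueous HCl would hydrolyse the acetal to 5-(pyridin-3-yl)pentanal F10, and Takai olefination (CrCl2, CHI3, THF) would give 3-[(5E)-6-iodohex-5-en-1-yl]pyridine F11. Vinyl compound 22 would be hydroborated with excess 9-BBN to 9-{2-[(3S,3aS,6aR)-1-[12-(pyridin-3-yl)dodecyl]hexahydro-1H-cyclopenta[c][1,2]oxazol-3-yl]ethyl}-9-borabicyclo[3.3.1]nonane F12, which is not isolated. Its coupling with the vinyl iodide [Pd(dppf)Cl2, AsPh3, Cs2CO3, DMF/THF/H2O] would give (3S,3aS,6aR)-1-[12-(pyridin-3-yl)dodecyl]-3-[(3E)-8-(pyridin-3-yl)oct-3-en-1-yl]hexahydro-1H-cyclopenta[c][1,2]oxazole F13, and diimide reduction under the conditions of step 16 would give 24.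

3. Step 12. N-benzoylation may compete with O-transfer at the hindered secondary amine, conversion may stall, and the pyridine nitrogen may be oxidised in part.

   The fallback makes the hydroxylamine by N-oxide formation and Cope elimination; it sets out from 19 and comes back at 21, by-passing 20. Conjugate addition of 19 to acrylonitrile (neat, 60 °C) would give methyl (2E)-3-[(1R,2R)-2-{(2-cyanoethyl)[12-(pyridin-3-yl)dodecyl]amino}cyclopentyl]prop-2-en-1-yl carbonate F14. One equivalent of mCPBA (K2CO3, CH2Cl2, −78 °C) should oxidise the tertiary amine selectively to the N-oxide methyl (2E)-3-[(1R,2R)-2-{(2-cyanoethyl)(oxido)[12-(pyridin-3-yl)dodecyl]azaniumyl}cyclopentyl]prop-2-en-1-yl carbonate F15, which is not isolated. On warming to rt it should undergo Cope elimination through the acidic hydrogen α to the nitrile to give 21.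

Further compounds
F1 | step 14 | methyl (1S,2R)-2-aminocyclopentane-1-carboxylate hydrochloride | COC(=O)[C@H]1CCC[C@H]1N.Cl
F2 | step 14 | methyl (1S,2R)-2-{[12-(pyridin-3-yl)dodecyl]amino}cyclopentane-1-carboxylate | COC(=O)[C@H]1CCC[C@H]1NCCCCCCCCCCCCc1cccnc1
F3 | step 14 | methyl (1S,2R)-2-{(benzoyloxy)[12-(pyridin-3-yl)dodecyl]amino}cyclopentane-1-carboxylate | COC(=O)[C@H]1CCC[C@H]1N(OC(=O)c1ccccc1)CCCCCCCCCCCCc1cccnc1
F4 | step 14 | methyl (1S,2R)-2-{hydroxy[12-(pyridin-3-yl)dodecyl]amino}cyclopentane-1-carboxylate | COC(=O)[C@H]1CCC[C@H]1N(O)CCCCCCCCCCCCc1cccnc1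
F5 | step 14 | (3aS,6aR)-1-[12-(pyridin-3-yl)dodecyl]hexahydro-3H-cyclopenta[c][1,2]oxazol-3-one | c1cncc(CCCCCCCCCCCCN2OC(=O)[C@H]3CCC[C@H]32)c1
F6 | step 14 | (3aS,6aR)-1-[12-(pyridin-3-yl)dodecyl]-3-[(trimethylsilyl)ethynyl]hexahydro-1H-cyclopenta[c][1,2]oxazol-3-ol | c1cncc(CCCCCCCCCCCCN2OC(O)(C#C[Si](C)(C)C)[C@H]3CCC[C@H]32)c1
F7 | step 14 | (3R,3aS,6aR)-1-[12-(pyridin-3-yl)dodecyl]-3-[(trimethylsilyl)ethynyl]hexahydro-1H-cyclopenta[c][1,2]oxazole | c1cncc(CCCCCCCCCCCCN2O[C@@H](C#C[Si](C)(C)C)[C@H]3CCC[C@H]32)c1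
F8 | step 14 | (3R,3aS,6aR)-3-ethynyl-1-[12-(pyridin-3-yl)dodecyl]hexahydro-1H-cyclopenta[c][1,2]oxazole | c1cncc(CCCCCCCCCCCCN2O[C@@H](C#C)[C@H]3CCC[C@H]32)c1
F9 | step 15 | 3-[4-(1,3-dioxolan-2-yl)butyl]pyridine | c1cncc(CCCCC2OCCO2)c1
F10 | step 15 | 5-(pyridin-3-yl)pentanal | O=CCCCCc1cccnc1
F11 | step 15 | 3-[(5E)-6-iodohex-5-en-1-yl]pyridine | I/C=C/CCCCc1cccnc1
F12 | step 15 | 9-{2-[(3S,3aS,6aR)-1-[12-(pyridin-3-yl)dodecyl]hexahydro-1H-cyclopenta[c][1,2]oxazol-3-yl]ethyl}-9-borabicyclo[3.3.1]nonane | c1cncc(CCCCCCCCCCCCN2O[C@@H](CCB4C5CCCC4CCC5)[C@H]3CCC[C@H]32)c1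
F13 | step 15 | (3S,3aS,6aR)-1-[12-(pyridin-3-yl)dodecyl]-3-[(3E)-8-(pyridin-3-yl)oct-3-en-1-yl]hexahydro-1H-cyclopenta[c][1,2]oxazole | c1cncc(CCCCCCCCCCCCN2O[C@@H](CC/C=C/CCCCc4cccnc4)[C@H]3CCC[C@H]32)c1
F14 | step 12 | methyl (2E)-3-[(1R,2R)-2-{(2-cyanoethyl)[12-(pyridin-3-yl)dodecyl]amino}cyclopentyl]prop-2-en-1-yl carbonate | COC(=O)OC/C=C/[C@H]1CCC[C@H]1N(CCC#N)CCCCCCCCCCCCc1cccnc1
F15 | step 12 | methyl (2E)-3-[(1R,2R)-2-{(2-cyanoethyl)(oxido)[12-(pyridin-3-yl)dodecyl]azaniumyl}cyclopentyl]prop-2-en-1-yl carbonate | COC(=O)OC/C=C/[C@H]1CCC[C@H]1[N+]([O-])(CCC#N)CCCCCCCCCCCCc1cccnc1
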